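| setting | larch | elm | alder | birch | ash |
|---|---|---|---|---|---|
| Xa | 0.300 M | 0.150 M | 0.300 M | 0.600 M | 1.40 M |
| Xb | 0.300 M | 0.150 M | 0.900 M | 0.300 M | 0.300 M |
| Xc | 0.00900 M | 0.00900 M | 0.00900 M | 0.00900 M | 0.00900 M |
| time |  |  |  |  | 6.3 h |

| run | time / h | [Xp] / M |
|---|---|---|
| larch run | 0.23 | 0.0033 |
| larch run | 0.69 | 0.0108 |
| larch run | 1.3 | 0.0281 |
| larch run | 2.1 | 0.0508 |
| larch run | 3.0 | 0.0802 |
| larch run | 4.0 | 0.1001 |
| larch run | 5.1 | 0.1196 |
| larch run | 6.3 | 0.1365 |
| elm run | 0.23 | 2 × 10⁻⁴ |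
| elm run | 0.69 | 5 × 10⁻⁴ |
| elm run | 1.3 | 0.0051 |
| elm run | 2.1 | 0.0124 |
| elm run | 3.0 | 0.0164 |
| elm run | 4.0 | 0.0264 |
| elm run | 5.1 | 0.0360 |
| elm run | 6.3 | 0.0454 |
| alder run | 0.23 | 0.0136 |
| alder run | 0.69 | 0.0580 |
| alder run | 1.3 | 0.1113 |
| alder run | 2.1 | 0.1615 |
| alder run | 3.0 | 0.2053 |
| alder run | 4.0 | 0.2359 |
| alder run | 5.1 | 0.2562 |
| alder run | 6.3 | 0.2774 |
| birch run | 0.23 | 0.0022 |
| birch run | 0.69 | 0.0169 |
| birch run | 1.3 | 0.0416 |
| birch run | 2.1 | 0.0801 |
| birch run | 3.0 | 0.1114 |
| birch run | 4.0 | 0.1490 |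
| birch run | 5.1 | 0.1722 |
| birch run | 6.3 | 0.2003 |

(standard deviation of a reading: 0.002 M)

* apparent order in [Xb] of the starting rate, round the charge of the larch run (the rate where two percent of its Xa have turned into Xp)
* apparent order in [Xa] of the starting rate, round the charge of the larch run (the rate where two percent of its Xa have turned into Xp) (one fixed amount of Xp, the same in the runs compared)
* Xp in the ash run at 6.3 h, as a share of the Xa charged

- Overall: Xa + Xb -> Xp, with Xc as catalyst.
- Constant volume, constant temperature.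
- The analysis sees a species whether free or bound.
- "The second partner" is Xb.
- An order is taken over about fifteen percent of the charge, up and down.

**Constants first.** No constant comes with this flask, so one is read from the runs. The last larch reading gives 0.442 M⁻¹ h⁻¹ for k, the apparent pair constant: the rate of Xp per [Xa][Xb], averaged from the start to that reading, early lag included. The last birch reading gives k = 0.368 M⁻¹ h⁻¹, smaller than in larch. This note's own reckoning draws the reciprocal of k straight through these two Xa charges, which puts ash at 0.255 M⁻¹ h⁻¹.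

**In the flask.** Ash holds 1.40 M Xa, 0.300 M Xb and 0.00900 M Xc. Xb is the limiting reagent, so Xp can reach at most 21.4% of the Xa charged. Xa can fall by no more than 0.300 M, so this reckoning takes it at the midpoint, 1.25 M, and treats the loss of Xb as pseudo-first-order, with constant 0.318 h⁻¹.

**At the sample.** By 6.3 h this reckoning gives 18.5% of the Xa charged to ash.

**Hands off.** Xb is not to be topped up. At 2.1 h, alder, with the Xa and Xc of larch but 0.900 M Xb, had made 0.1615 M Xp against 0.0508 M in larch.

**The forecast.** It gives starting-rate orders round the larch charge of 1 in Xb and 0.52 in Xa, and 18.5% for ash, holding that “k sags mildly with Xa”. Had birch shown the k of larch, this note's arithmetic would put ash at 20.8%.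

**The result.** Ash stands at 17.6% of its Xa. Round the larch charge, the starting rate has orders 1.0 in Xb and 0.46 in Xa.

    G + Xa ⇌ Xc.Xa, settled at all times (1.300 M⁻¹)
    Xc.Xa + Xb → Xp + G (56.16 M⁻¹ h⁻¹)
    Xc + Xb → G + Xb (5.148 M⁻¹ h⁻¹)

**Carried on.** Birch, with twice the Xa of larch, ran at 1.3 times the larch rate at equal Xp. Read back through the first-order loss of Xb, the ash result makes k in ash 0.220 M⁻¹ h⁻¹, half of the larch value. Alder starts from the Xa charge of larch, and its mean [Xb] up to half conversion is 0.825 M. The larch k with that mean gives Xa in alder a first-order half-time of 1.90 h, and alder's Xp came to half of its Xa at 1.89 h.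

The readings come from a simulation on assumed constants; scatter was added.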